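The cyclohexene ring is numbered C1 (carbinol bearing C7H2OAc), C2/C3 (benzoates), C4=C5, C6 (acetate). The route exploits the C1(OH)–C6(OAc)–C5=C4 array, an alk-1-ene-3,4-diol monoacetate closed into the ring. The two-carbon unit C6–C5 is inserted between a C1 ketone and a C4 vinyl group. In one flask a γ-acetoxyallylindium reagent adds to acyclic keto-olefin 6 (C6–C1 bond, both new stereocentres). A ruthenium carbene then closes C4=C5 with loss of ethylene, giving the fully acylated target directly. Ketone 6 carries C2 and C3, already benzoylated, as the central carbons of D-mannitol. No protecting group is used.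

Key step: step 7

Remark: compound 1 (mitobronitol) is taken as a purchasable D-mannitol derivative. Compounds 4 and 5 are C5-epimer mixtures and 9 is an E/Z mixture, so these elements are left open in their SMILES. Both are erased or equilibrated later.

Step 1
Reactants: 1 1,6-dibromo-1,6-dideoxy-D-mannitol
Product: 2 2,3,4,5-tetra-O-benzoyl-1,6-dibromo-1,6-dideoxy-D-mannitol
Conditions: BzCl (4.5 equiv), pyridine, cat. DMAP, CH2Cl2, 0 °C → rt
Reagents that add atoms: benzoyl chloride, O=C(Cl)c1ccccc1
Why: Exhaustive O-acylation of the four secondary hydroxyls with nucleophilic catalysis, under weakly basic conditions that should not close the bromohydrins to epoxides; no stereocentre is touched.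

Step 2
Reactants: 2 2,3,4,5-tetra-O-benzoyl-1,6-dibromo-1,6-dideoxy-D-mannitol
Product: 3 (3R,4R)-hexa-1,5-diene-3,4-diyl dibenzoate
Conditions: activated Zn dust, AcOH/THF, 50 °C
Reagents that add atoms: none
Why: Twofold zinc-mediated reductive β-elimination (Boord-type olefin synthesis) of the vicinal bromo-benzoate at each terminus expels the O-2 and O-5 benzoates and leaves the two central stereocentres with the benzoates that the target keeps.

Step 3
Reactants: 3 (3R,4R)-hexa-1,5-diene-3,4-diyl dibenzoate
Product: 4 (3R,4R,5RS)-5,6-dihydroxyhex-1-ene-3,4-diyl dibenzoate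
Conditions: OsO4 (1 mol %), NMO (0.8 equiv), citric acid, t-BuOH/H2O, 0 °C → rt, stopped at partial conversion, 3 recycled
Reagents that add atoms: osmium tetroxide (catalytic oxygen carrier), O=[Os](=O)(=O)=O; N-methylmorpholine N-oxide, C[N+]1([O-])CCOCC1; water, O
Why: Upjohn-type catalytic syn-dihydroxylation of one of two homotopic vinyl groups, so regiochemistry is not an issue and limiting oxidant should hold the reaction at the mono-adduct, while the new C5 centre forms as an epimer mixture erased in step 5 and the acidic buffer suppresses benzoyl migration.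

Step 4
Reactants: 4 (3R,4R,5RS)-5,6-dihydroxyhex-1-ene-3,4-diyl dibenzoate
Product: 5 (3R,4R,5RS)-6-acetoxy-5-hydroxyhex-1-ene-3,4-diyl dibenzoate
Conditions: AcCl (1.05 equiv), 2,4,6-collidine, CH2Cl2, −78 °C
Reagents that add atoms: acetyl chloride, CC(=O)Cl
Why: Kinetically controlled acylation of the primary over the secondary hydroxyl with a hindered pyridine base at low temperature installs the C7 acetate of the target.

Step 5
Reactants: 5 (3R,4R,5RS)-6-acetoxy-5-hydroxyhex-1-ene-3,4-diyl dibenzoate
Product: 6 (3R,4S)-6-acetoxy-5-oxohex-1-ene-3,4-diyl dibenzoate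
Conditions: Dess–Martin periodinane, CH2Cl2, 0 °C → rt
Reagents that add atoms: none
Why: Dess–Martin oxidation of the remaining secondary alcohol under neutral, non-enolising conditions should converge both C5 epimers on one ketone without β-elimination of benzoate or epimerisation at the α-carbon.

Step 6
Reactants: 7 acrolein; 8 acetyl bromide
Product: 9 3-bromoprop-1-en-1-yl acetate (E/Z mixture)
Conditions: cat. ZnCl2, CH2Cl2, −20 °C → rt
Reagents that add atoms: none
Why: Lewis-acid-catalysed 1,4-addition of the acyl bromide to the enal (O-acylation with bromide capture at C3, any 1,2-adduct equilibrating) is a known entry to 3-halopropenyl esters, and the E/Z mixture is inconsequential because the derived allylindium species equilibrates.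

Step 7
Reactants: 6 (3R,4S)-6-acetoxy-5-oxohex-1-ene-3,4-diyl dibenzoate; 9 3-bromoprop-1-en-1-yl acetate
Product: 12 [(1R,2S,3R,6S)-6-acetoxy-2,3-bis(benzoyloxy)-1-hydroxycyclohex-4-en-1-yl]methyl acetate (target), via acetoxyallylindium reagent 10 (not isolated), via octadienol 11 (not isolated)
Conditions: In powder, 9 (1.5 equiv), THF, rt, 30 min; 6, 0 °C → rt; H2O (5 equiv); then CH2Cl2 (to 5 mM), Hoveyda–Grubbs II (5 mol %), 40 °C, same flask
Reagents that add atoms: none
Why: Indium inserts into 9 to give the γ-acetoxyallylindium species 10, held in the Z form by internal C=O→In coordination, which attacks the ketone of 6 through its oxygen-bearing γ-carbon in a chair Zimmerman–Traxler transition state (C6–C1 bond); after protonation of the alkoxide the ruthenium alkylidene engages the two terminal vinyl groups of 11 and releases ethylene (C4=C5 bond). The closest known reaction types are the indium-mediated Barbier α-acyloxyallylation of carbonyl compounds and the diene ring-closing metathesis used for carbohydrate-to-conduritol carbocyclisation, here run in sequence in one flask. The only ring formed, the cyclohexene, is closed by RCM of the octa-1,7-diene, the ring size enforcing the Z alkene. C1 is controlled by the C2 stereocentre through a polar Felkin–Anh approach anti to the non-chelating benzoyloxy group, which should place 1-OH and 2-OBz erythro, that is cis on the ring. C6 is controlled by the Z geometry of 10 with the larger C2 branch of the ketone equatorial in the chair, which should give the syn (threo) C1/C6 pair, that is 6-OAc trans to 1-OH. The step needs attack on the ketone in the presence of four esters without enolisation or loss of benzoate, secured by the low basicity of allylindium reagents and the activation of the ketone by its two α-acyloxy groups, while preforming 10 keeps indium metal away from the reducible α-acyloxy ketone and high dilution favours ring closure over oligomerisation.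

Compound list
1 | 1,6-dibromo-1,6-dideoxy-D-mannitol (mitobronitol) | BrC[C@@H](O)[C@@H](O)[C@H](O)[C@H](O)CBr | starting material
2 | 2,3,4,5-tetra-O-benzoyl-1,6-dibromo-1,6-dideoxy-D-mannitol | BrC[C@@H](OC(=O)c1ccccc1)[C@@H](OC(=O)c1ccccc1)[C@H](OC(=O)c1ccccc1)[C@H](OC(=O)c1ccccc1)CBr | intermediate
3 | (3R,4R)-hexa-1,5-diene-3,4-diyl dibenzoate | C=C[C@@H](OC(=O)c1ccccc1)[C@H](OC(=O)c1ccccc1)C=C | intermediate
4 | (3R,4R,5RS)-5,6-dihydroxyhex-1-ene-3,4-diyl dibenzoate (C5 epimers) | C=C[C@@H](OC(=O)c1ccccc1)[C@H](OC(=O)c1ccccc1)C(O)CO | intermediate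
5 | (3R,4R,5RS)-6-acetoxy-5-hydroxyhex-1-ene-3,4-diyl dibenzoate (C5 epimers) | C=C[C@@H](OC(=O)c1ccccc1)[C@H](OC(=O)c1ccccc1)C(O)COC(C)=O | intermediate
6 | (3R,4S)-6-acetoxy-5-oxohex-1-ene-3,4-diyl dibenzoate | C=C[C@@H](OC(=O)c1ccccc1)[C@H](OC(=O)c1ccccc1)C(=O)COC(C)=O | intermediate
7 | acrolein | C=CC=O | starting material
8 | acetyl bromide | CC(=O)Br | starting material
9 | 3-bromoprop-1-en-1-yl acetate (E/Z mixture) | CC(=O)OC=CCBr | intermediate
10 | (Z)-3-acetoxyallylindium sesquibromide, drawn as its RInBr2 component | CC(=O)O/C=C\C[In](Br)Br | intermediate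
11 | (3R,4S,5R,6S)-6-acetoxy-5-(acetoxymethyl)-5-hydroxyocta-1,7-diene-3,4-diyl dibenzoate | CC(=O)OC[C@@]([C@@H](OC(=O)c1ccccc1)[C@H](OC(=O)c1ccccc1)C=C)(O)[C@@H](OC(C)=O)C=C | intermediate
12 | [(1R,2S,3R,6S)-6-acetoxy-2,3-bis(benzoyloxy)-1-hydroxycyclohex-4-en-1-yl]methyl acetate | CC(=O)OC[C@@]1(O)[C@@H](OC(C)=O)C=C[C@@H](OC(=O)c2ccccc2)[C@@H]1OC(=O)c1ccccc1 | target

Total step count: 7. Longest linear sequence: 6 (steps 1–5 and 7).

Steps most likely to fail

Step 7. The addition could show poor facial or simple diastereoselection. Acetyl could migrate in the indium alkoxide. Enol acetate residues could deactivate the ruthenium catalyst.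
- The fallback sets out from 6 and comes back at 12. It takes the C6 stereocentre out of the C–C bond-forming event.
- Plain allylindium (allyl bromide, In, THF/H2O) is used, followed by the ruthenium catalyst in the same flask. This should pass through the homoallylic tertiary alcohol F1, where only C1 is new, to the 6-deoxy cyclohexene F2.
- Allylic oxidation of the only ring CH2 (Rh2(cap)4, TBHP) should give the enone F3.
- Hydroxyl-directed reduction with Me4NBH(OAc)3 in MeCN/AcOH delivers hydride from the face of the C1 hydroxyl and should give the trans-diol F4.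
- Ac2O/pyridine acetylates the secondary but not the tertiary hydroxyl and returns to 12.

Step 3. The second, homotopic vinyl group could be over-oxidised, and benzoyl could migrate onto the newly formed secondary hydroxyl in the aqueous amine medium.
- The fallback sets out from 3 and comes back at 5. It avoids the free diol.
- Mono-epoxidation with mCPBA in a non-aqueous medium, at partial conversion, should give the mono-epoxide F5.
- (salen)Co(III)-catalysed addition of acetic acid at the terminal epoxide carbon gives the primary acetate/secondary alcohol 5 directly, which also removes the selective acetylation.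

Step 4. The primary and secondary hydroxyls could be discriminated incompletely, or acyl groups could scramble between O-4, O-5 and O-6.
- The fallback sets out from 4 and comes back at 6. It reverses the order of events.
- Chemoselective oxidation of the secondary carbinol of the vicinal diol with [(neocuproine)Pd(OAc)]2(OTf)2 and benzoquinone should give the hydroxy ketone F6.
- Its single remaining hydroxyl is then acetylated (AcCl, collidine) to give 6, so no hydroxyl differentiation by acylation is needed.

Further compounds
F1 | step 7 | (3R,4S,5S)-5-(acetoxymethyl)-5-hydroxyocta-1,7-diene-3,4-diyl dibenzoate | CC(=O)OC[C@@]([C@@H](OC(=O)c1ccccc1)[C@H](OC(=O)c1ccccc1)C=C)(O)CC=C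
F2 | step 7 | [(1S,2S,3R)-2,3-bis(benzoyloxy)-1-hydroxycyclohex-4-en-1-yl]methyl acetate | CC(=O)OC[C@@]1(O)CC=C[C@@H](OC(=O)c2ccccc2)[C@@H]1OC(=O)c1ccccc1
F3 | step 7 | [(1S,2S,3R)-2,3-bis(benzoyloxy)-1-hydroxy-6-oxocyclohex-4-en-1-yl]methyl acetate | CC(=O)OC[C@@]1(O)C(=O)C=C[C@@H](OC(=O)c2ccccc2)[C@@H]1OC(=O)c1ccccc1
F4 | step 7 | [(1R,2S,3R,6S)-2,3-bis(benzoyloxy)-1,6-dihydroxycyclohex-4-en-1-yl]methyl acetate | CC(=O)OC[C@@]1(O)[C@@H](O)C=C[C@@H](OC(=O)c2ccccc2)[C@@H]1OC(=O)c1ccccc1
F5 | step 3 | 5,6-epoxyhex-1-ene-3,4-diyl dibenzoate, mono-epoxide of 3 (C5 epimers) | C=C[C@@H](OC(=O)c1ccccc1)[C@H](OC(=O)c1ccccc1)C1CO1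
F6 | step 4 | (3R,4S)-6-hydroxy-5-oxohex-1-ene-3,4-diyl dibenzoate | C=C[C@@H](OC(=O)c1ccccc1)[C@H](OC(=O)c1ccccc1)C(=O)CO
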